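Target slips into isomer of the product B slowly, yet its lifetime by that forward step, 3.14 min, is shorter than the 5.0 min on the clock. Time held divided by that lifetime gives 1.59, the drain count.

| flask | substrate | partner | time | remark |
|---|---|---|---|---|
| Thursday's | 10 mM | 20.0 mM (fed, over 2.50 min) | 5.0 min | all but partner at the start; partner goes in evenly over 2.50 min, the run ends at 5.0 min |
| Monday's | 10 mM | 20.0 mM | 5.0 min | everything together in a closed stirred flask, run for 5.0 min |
| Sunday's | 10 mM | 20.0 mM |  | a single well-mixed tank run continuously and read at steady state, 5.0 min in it on average |
| Friday's | 10 mM (fed, over 2.50 min) | 20.0 mM | 5.0 min | all but substrate at the start; substrate goes in evenly over 2.50 min, the run ends at 5.0 min |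

    target ⇌ isomer of the product B (K1 = 1.6, k1 = 0.0053 /s)
    substrate + partner ⇌ isomer of the product A (K2 = 2200 /M, k2 = 0.024 /M/s)
    2 substrate → homo dimer (k3 = 10 /M/s)
    substrate + partner ⇌ target (K4 = 25 /M, k4 = 1.5 /M/s)

- the set-up with the highest share of target in all that became target or isomer of the product A or isomer of the product B, at the outlet or at the end ("none" if the first two lie within 2 percentage points) (Thursday's / Monday's / Sunday's / Friday's / none)
- share of target in all that became target or isomer of the product A or isomer of the product B, at the outlet or at the end, Thursday's
- share of target in all that became target or isomer of the product A or isomer of the product B, at the outlet or at the end, Monday's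
- share of target in all that became target or isomer of the product A or isomer of the product B, at the outlet or at the end, Sunday's
- share of target in all that became target or isomer of the product A or isomer of the product B, at the outlet or at the end, Friday's

- percentages count the substrate that a species holds: one homo dimer counts as two
- a doubled species enters its step squared and goes two at a time
- the stated concentrations are those of everything mixed, before any reaction; amounts are the same in each set-up
- the feed brings no volume worth counting
- run time (Thursday's): 5.0 min

My reckoning goes by hand for Sunday's tank, where steady balances close; for the other set-ups it reaches no number.

1. Ceiling. In Sunday's tank, isomer of the product B enters from target and leaves by its way back and by the outflow. The tank therefore holds 0.797 of it per target: the count divided by one plus the count over the drain's equilibrium constant. With no isomer of the product A counted, target's share is at most 55.6%.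

2. Floor, taken as an estimate for Sunday's tank. If the three products stood in full balance, at the ratios of their equilibrium constants, target's share would be 1.10%.

3. Tightening. Target and isomer of the product A both form from substrate and partner, so those two concentrations cancel in their ratio. The rate constant of the falling back of isomer of the product A, times the stay, comes to 0.00327, hardly any, so that way is dropped. Target's net loss rate is its return to substrate, plus the drain, plus the outflow, less what comes back from isomer of the product B. This gives 0.317 of isomer of the product A per target.

4. Sunday's share by hand is one over one plus both ratios, 47.3%.

The forecast chose Sunday's, reasoning that “the share of target depends mainly on how young the product is at read-out”. It gave Thursday's 32% (27% to 37%), Monday's 21% (17% to 26%), Sunday's 47% (45% to 49%) and Friday's 21% (17% to 26%). Its Sunday's figure lies inside the bracket.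

The simulation gives Sunday's as best: Thursday's 36.1%, Monday's 24.3%, Sunday's 47.3%, Friday's 25.3%. A run overturning that choice would have to bring Sunday's lead over Thursday's, 11 percentage points, under 2 points.

In Sunday's tank, the half-life of target by the drain step alone, forward rate only, is 2.2 min, shorter than the average stay of 5.0 min; that stay is a drain count of 1.59, and the share reads 47.3%. In Monday's closed flask the same count of 1.59 goes with a share of 24.3% and 2.32% of the charged substrate left, and at 50.0 min, a drain count of 15.9, the share reads 6.72%.

The constants were drawn at random within sensible limits, and the outcome is calculated.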